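**Retrosynthetic overview**

1. The biaryl bond C2(ring A)–C1'(ring B) is made last, by a dehydrogenative (oxidative) cross-coupling of free 2-allylphenol with the complete 4-allylphenyl tert-alkyl ether. This is a reagent copy of the oxidative ortho–para phenol coupling presumed to build the honokiol biaryl, and it needs no halide, boron or protecting group on either partner.
2. The enabling feature: on ring B the biaryl carbon C1' is para to the phenolic C4'–OH, and the only other substituent (allyl, C3') is ortho to that OH. On ring A the biaryl carbon C2 is ortho to the ether oxygen on C1, and the para carbon C4 is blocked by allyl. The bond therefore joins the innate electrophilic site of an oxidised 2-allylphenol to the only activated site of the ether.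
3. The aryl–O bond comes from O-arylation of the tertiary alkoxide (C3 configuration already fixed) with a diaryliodonium salt; the isopropenyl group serves as masked C11 carbinol (hydrated afterwards), and the allyl group is added by Stille coupling.
4. Decalin: ring B is bought as (+)-dihydrocarvone (C7); ring A is closed by an auxiliary-controlled Michael addition and aldol condensation (Robinson annulation, sets C10); Birch reduction sets C5 (trans fusion); equatorial methyl transfer to the C3 ketone sets C3.
5. Both benzene rings are purchased intact.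

Key step: step 8

Remark on the chemistry (numbering): the decalin is numbered like a eudesmane (C3 = ether carbon, C5 = ring-fusion CH, C7 = carbon bearing the side chain, C10 = angular quaternary carbon, C11 = side-chain carbinol carbon; β = face of the angular methyl). The target is then 3α-aryloxy-3β-methyl, 5α-H, 7β-(2-hydroxypropan-2-yl), 10β-methyl, which is (2R,4aS,7R,8aS) when the decalin is numbered from the ether carbon.
Remark on the chemistry (starting material): commercial (+)-dihydrocarvone is a mixture of C2 epimers, both 5R; they converge in step 1 because C2 passes through the enamine.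

**Route**

Step 1
Reactants: 1 (+)-dihydrocarvone; 2 (R)-1-phenylethylamine; 3 methyl vinyl ketone
Product: 6 (2S,5R)-2-methyl-2-(3-oxobutyl)-5-(prop-1-en-2-yl)cyclohexan-1-one, via ketimine 4 (not isolated), via Michael-adduct ketimine 5 (not isolated)
Conditions: 2, TsOH (cat.), toluene, reflux, Dean–Stark; then 3, THF, 40 °C; then 10% aq AcOH, rt
Reagents that add atoms: water, O
Why: Asymmetric Michael addition of a chiral ketimine through its more substituted secondary enamine tautomer: the enone is delivered in a compact aza-ene-like transition state to the enamine face left open by the (R)-1-phenylethyl group (matched with the 5R centre), which sets the quaternary carbon as 2S (angular methyl cis to the isopropenyl group), and mild acid hydrolysis releases the diketone and the auxiliary.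

Step 2
Reactants: 6 (2S,5R)-2-methyl-2-(3-oxobutyl)-5-(prop-1-en-2-yl)cyclohexan-1-one
Product: 7 (4aS,7R)-4a-methyl-7-(prop-1-en-2-yl)-4,4a,5,6,7,8-hexahydronaphthalen-2(3H)-one
Conditions: NaOMe (0.2 equiv), MeOH, rt to 50 °C
Reagents that add atoms: none
Why: Intramolecular aldol condensation (6-exo-trig addition of the methyl ketone enolate to the ring carbonyl, then E1cB dehydration) completes the Robinson annulation and closes ring A; neither existing stereocentre is enolisable.

Step 3
Reactants: 7 (4aS,7R)-4a-methyl-7-(prop-1-en-2-yl)-4,4a,5,6,7,8-hexahydronaphthalen-2(3H)-one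
Product: 8 (4aS,7R,8aS)-4a-methyl-7-(prop-1-en-2-yl)octahydronaphthalen-2(1H)-one (trans-fused)
Conditions: Li, NH3(l), THF, t-BuOH (1 equiv), −78 °C; then NH4Cl
Reagents that add atoms: none
Why: Dissolving-metal enone reduction (Birch conditions): the C5 carbanion is protonated axially, anti to the angular methyl, so the trans-decalone (H-5 α) should result, while the carbonyl is protected as its lithium enolate and the isolated 1,1-disubstituted alkene is not reduced.

Step 4
Reactants: 8 (4aS,7R,8aS)-4a-methyl-7-(prop-1-en-2-yl)octahydronaphthalen-2(1H)-one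
Product: 9 (2R,4aS,7R,8aS)-2,4a-dimethyl-7-(prop-1-en-2-yl)decahydronaphthalen-2-ol (axial OH, equatorial CH3)
Conditions: MeTi(OiPr)3 (2 equiv), Et2O, −30 °C to rt; aq NH4Cl
Reagents that add atoms: methyltitanium triisopropoxide, C[Ti](OC(C)C)(OC(C)C)OC(C)C
Why: Carbonyl addition of a bulky, non-basic methyltitanium reagent: in the locked trans-decalone the axial (α) approach is screened by the axial hydrogens at C1 and C5, so methyl should be delivered equatorially from the β face, giving the axial 3α-alcohol with equatorial 3β-methyl (2R) without enolisation.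

Step 5
Reactants: 9 (2R,4aS,7R,8aS)-2,4a-dimethyl-7-(prop-1-en-2-yl)decahydronaphthalen-2-ol; 10 bis(4-bromophenyl)iodonium trifluoromethanesulfonate
Product: 12 1-bromo-4-{[(2R,4aS,7R,8aS)-2,4a-dimethyl-7-(prop-1-en-2-yl)decahydronaphthalen-2-yl]oxy}benzene, via sodium alkoxide 11 (not isolated)
Conditions: NaH, THF/toluene, 50 °C; then 10 (1.3 equiv), rt
Reagents that add atoms: none
Why: O-Arylation of a tertiary alkoxide with a diaryliodonium salt (ligand exchange at iodine(III), then ligand coupling) forms the hindered tert-alkyl aryl ether without touching the C3–O bond, so the configuration from step 4 is retained; the isopropenyl group stands in for the second tertiary alcohol, so only one OH can be arylated.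

Step 6
Reactants: 12 1-bromo-4-{[(2R,4aS,7R,8aS)-2,4a-dimethyl-7-(prop-1-en-2-yl)decahydronaphthalen-2-yl]oxy}benzene
Product: 14 2-[(2R,4aS,7R,8aS)-7-(4-bromophenoxy)-4a,7-dimethyldecahydronaphthalen-2-yl]propan-2-ol, via alkylmercury acetate 13 (not isolated)
Conditions: Hg(OAc)2, THF/H2O (1:1), rt; then 3 M NaOH, NaBH4, 0 °C
Reagents that add atoms: water, O
Why: Markovnikov oxymercuration–demercuration of the only alkene (1,1-disubstituted) should give the tertiary carbinol under near-neutral conditions that leave the aryl bromide and the acid-labile tert-alkyl aryl ether intact; C7 is not involved.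

Step 7
Reactants: 14 2-[(2R,4aS,7R,8aS)-7-(4-bromophenoxy)-4a,7-dimethyldecahydronaphthalen-2-yl]propan-2-ol
Product: 15 2-[(2R,4aS,7R,8aS)-7-(4-allylphenoxy)-4a,7-dimethyldecahydronaphthalen-2-yl]propan-2-ol
Conditions: allylSnBu3 (1.5 equiv), Pd(PPh3)4 (5 mol%), DMF, 90 °C
Reagents that add atoms: allyltributylstannane, C=CC[Sn](CCCC)(CCCC)CCCC
Why: Stille coupling of the aryl bromide with the allylstannane is neutral and tolerates the free tertiary alcohol and the tert-alkyl aryl ether; a short reaction time should limit migration of the allyl double bond into conjugation.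

Step 8
Reactants: 15 2-[(2R,4aS,7R,8aS)-7-(4-allylphenoxy)-4a,7-dimethyldecahydronaphthalen-2-yl]propan-2-ol; 16 2-allylphenol
Product: 19 2-allyl-4-[5-allyl-2-{[(2R,4aS,7R,8aS)-7-(2-hydroxypropan-2-yl)-2,4a-dimethyldecahydronaphthalen-2-yl]oxy}phenyl]phenol (target), via aryloxy-λ3-iodane 17 (not isolated), via 4-arylcyclohexa-2,5-dienone 18 (not isolated)
Conditions: PhI(OAc)2 (1.0 equiv), HFIP/CH2Cl2 (4:1), −20 °C; 16 and oxidant added slowly to 15 (2 equiv, excess recovered)
Reagents that add atoms: none
Why: PhI(OAc)2 can exchange a ligand only with the single ArO–H in the flask (16) to give 17, which in HFIP collapses with loss of PhI and acetate to a 2-allylphenoxonium-type species; C2 of ether 15 (ortho to the ether oxygen) attacks its para carbon in a Friedel–Crafts manner, the Wheland intermediate loses H+ to give dienone 18, and 18 tautomerises to phenol 19. The closest known reaction type is the iodine(III)-mediated (and the related anodic) para-selective dehydrogenative cross-coupling of phenols with alkoxyarenes in fluoroalcohols, itself a chemical counterpart of enzymatic oxidative phenol coupling. The step closes no ring and creates no stereocentre (C4 of 18 is transient), and the four decalin stereocentres are remote spectators. It needs chemoselective oxidation of 16, hetero- rather than homo-coupling, para attack on ring B and a single site on ring A: the first is secured because 15 has no phenolic OH and its tertiary alcohol is a poor ligand for iodine, the second by HFIP hydrogen-bonding to unreacted 16 (lowering its nucleophilicity) together with the excess of 15 and slow addition, the third by the allyl group blocking one ortho position while the free para carbon is the most electrophilic, and the fourth by the C4 allyl group of 15, which leaves only the two equivalent carbons ortho to oxygen activated. The tert-alkyl aryl ether, the tertiary alcohol and both terminal alkenes should survive because acetic acid is the only acid formed and the oxidant is consumed by the phenol at −20 °C, and keeping the oxidant at one equivalent protects the product phenol from further oxidation.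

**Compound list**

1 | (+)-dihydrocarvone, (2R,5R)-2-methyl-5-(prop-1-en-2-yl)cyclohexan-1-one | C[C@@H]1CC[C@@H](C(C)=C)CC1=O | starting material
2 | (R)-1-phenylethylamine | C[C@@H](N)c1ccccc1 | starting material
3 | methyl vinyl ketone (but-3-en-2-one) | CC(=O)C=C | starting material
4 | ketimine of 1 with 2 (not isolated; C2 epimerisable through the enamine) | C[C@@H]1CC[C@@H](C(C)=C)CC1=N[C@H](C)c1ccccc1 | intermediate
5 | Michael-adduct ketimine, the (R)-1-phenylethyl imine of 6 (not isolated) | CC(=O)CC[C@]1(C)CC[C@@H](C(C)=C)CC1=N[C@H](C)c1ccccc1 | intermediate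
6 | (2S,5R)-2-methyl-2-(3-oxobutyl)-5-(prop-1-en-2-yl)cyclohexan-1-one | CC(=O)CC[C@]1(C)CC[C@@H](C(C)=C)CC1=O | intermediate
7 | (4aS,7R)-4a-methyl-7-(prop-1-en-2-yl)-4,4a,5,6,7,8-hexahydronaphthalen-2(3H)-one | O=C1CC[C@]2(C)CC[C@@H](C(C)=C)CC2=C1 | intermediate
8 | (4aS,7R,8aS)-4a-methyl-7-(prop-1-en-2-yl)octahydronaphthalen-2(1H)-one, trans-fused | O=C1CC[C@]2(C)CC[C@@H](C(C)=C)C[C@H]2C1 | intermediate
9 | (2R,4aS,7R,8aS)-2,4a-dimethyl-7-(prop-1-en-2-yl)decahydronaphthalen-2-ol | O[C@]1(C)CC[C@]2(C)CC[C@@H](C(C)=C)C[C@H]2C1 | intermediate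
10 | bis(4-bromophenyl)iodonium trifluoromethanesulfonate | Brc1ccc([I+]c2ccc(Br)cc2)cc1.[O-]S(=O)(=O)C(F)(F)F | starting material
11 | sodium alkoxide of 9 (not isolated) | [Na+].[O-][C@]1(C)CC[C@]2(C)CC[C@@H](C(C)=C)C[C@H]2C1 | intermediate
12 | 1-bromo-4-{[(2R,4aS,7R,8aS)-2,4a-dimethyl-7-(prop-1-en-2-yl)decahydronaphthalen-2-yl]oxy}benzene | Brc1ccc(O[C@]2(C)CC[C@]3(C)CC[C@@H](C(C)=C)C[C@H]3C2)cc1 | intermediate
13 | acetoxy{2-[(2R,4aS,7R,8aS)-7-(4-bromophenoxy)-4a,7-dimethyldecahydronaphthalen-2-yl]-2-hydroxypropyl}mercury (not isolated; C11 epimers) | Brc1ccc(O[C@]2(C)CC[C@]3(C)CC[C@@H](C(C)(O)C[Hg]OC(C)=O)C[C@H]3C2)cc1 | intermediate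
14 | 2-[(2R,4aS,7R,8aS)-7-(4-bromophenoxy)-4a,7-dimethyldecahydronaphthalen-2-yl]propan-2-ol | Brc1ccc(O[C@]2(C)CC[C@]3(C)CC[C@@H](C(C)(C)O)C[C@H]3C2)cc1 | intermediate
15 | 2-[(2R,4aS,7R,8aS)-7-(4-allylphenoxy)-4a,7-dimethyldecahydronaphthalen-2-yl]propan-2-ol | C=CCc1ccc(O[C@]2(C)CC[C@]3(C)CC[C@@H](C(C)(C)O)C[C@H]3C2)cc1 | intermediate
16 | 2-allylphenol | C=CCc1ccccc1O | starting material
17 | acetoxy(2-allylphenoxy)phenyl-λ3-iodane (not isolated) | CC(=O)OI(Oc1ccccc1CC=C)c1ccccc1 | intermediate
18 | 2-allyl-4-[5-allyl-2-{[(2R,4aS,7R,8aS)-7-(2-hydroxypropan-2-yl)-2,4a-dimethyldecahydronaphthalen-2-yl]oxy}phenyl]cyclohexa-2,5-dien-1-one (not isolated; C4 of the dienone undefined) | C=CCC1=CC(c2cc(CC=C)ccc2O[C@]2(C)CC[C@]3(C)CC[C@@H](C(C)(C)O)C[C@H]3C2)C=CC1=O | intermediate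
19 | 2-allyl-4-[5-allyl-2-{[(2R,4aS,7R,8aS)-7-(2-hydroxypropan-2-yl)-2,4a-dimethyldecahydronaphthalen-2-yl]oxy}phenyl]phenol | C=CCc1ccc(O[C@]2(C)CC[C@]3(C)CC[C@@H](C(C)(C)O)C[C@H]3C2)c(-c2ccc(O)c(CC=C)c2)c1 | target

**Step count and risks**

Total step count: 8. Longest linear sequence: 8 steps (1 to 19).

Steps most likely to fail:

1. Step 8. The oxidised phenol may be captured by a second molecule of 16, by acetate or by solvent faster than by C2 of 15, which is a weaker and more shielded nucleophile than the polyalkoxyarenes usual in this coupling. The result would be homo-coupling and over-oxidation; attack at the open ortho position of the phenol would give a regioisomeric biaryl. Fallback (Suzuki–Miyaura union of pre-functionalised partners): it sets out from tertiary alcohol 9 and comes back at target 19. Sodium alkoxide 11 (NaH, DMF) displaces fluoride from 3-bromo-4-fluorobenzaldehyde (SNAr) to give bromo aldehyde F1. Oxymercuration as in step 6 gives alkylmercury acetate F2, and the NaBH4 of the demercuration also reduces the aldehyde, giving benzylic alcohol F3. Appel bromination (CBr4, PPh3, CH2Cl2, 0 °C) of the primary OH gives benzylic bromide F4. Stille coupling with tributyl(vinyl)stannane (Pd(PPh3)4, THF, 60 °C), which should engage the benzylic C–Br bond much faster than the hindered aryl C–Br bond, gives 4-allyl-2-bromophenyl ether F5. Suzuki–Miyaura coupling (Pd(OAc)2/SPhos, K3PO4, dioxane/H2O, 80 °C) with boronate F6, made from commercial 2-allyl-4-bromophenol by Miyaura borylation (B2pin2, PdCl2(dppf), KOAc, dioxane, 80 °C), then gives 19.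

2. Step 5. Ligand coupling at iodine may be slowed by the axial, hindered alkoxide, so that ortho-deprotonation of the iodonium salt to an aryne (regioisomeric ethers) or simple return of 9 takes over. Fallback (activated SNAr, then build the allyl group from the activating group): it sets out from 9 and comes back at 15. Sodium alkoxide 11 (NaH, DMF) displaces fluoride from 4-fluorobenzaldehyde to give aldehyde F7. Oxymercuration gives alkylmercury acetate F8, and NaBH4 demercuration with concurrent aldehyde reduction gives benzylic alcohol F9. Appel bromination gives benzylic bromide F10. Stille coupling with tributyl(vinyl)stannane (Pd(PPh3)4, THF, 60 °C) gives 15.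

3. Step 4. Facial selectivity of methyl transfer may be insufficient (axial delivery gives the C3 epimer). Fallback (two-step methylene transfer and hydride opening): it sets out from ketone 8 and comes back at 9. Corey–Chaykovsky reaction with dimethylsulfoxonium methylide (Me3S(O)I, NaH, DMSO, rt), which adds reversibly and places the new carbon equatorial, gives spiro-epoxide F11 with axial oxygen. LiAlH4 (THF, 0 °C) opens the oxirane at CH2 to give 9.

Further compounds
F1 | step 8 | 3-bromo-4-{[(2R,4aS,7R,8aS)-2,4a-dimethyl-7-(prop-1-en-2-yl)decahydronaphthalen-2-yl]oxy}benzaldehyde | O=Cc1ccc(O[C@]2(C)CC[C@]3(C)CC[C@@H](C(C)=C)C[C@H]3C2)c(Br)c1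
F2 | step 8 | acetoxy{2-[(2R,4aS,7R,8aS)-7-(2-bromo-4-formylphenoxy)-4a,7-dimethyldecahydronaphthalen-2-yl]-2-hydroxypropyl}mercury | O=Cc1ccc(O[C@]2(C)CC[C@]3(C)CC[C@@H](C(C)(O)C[Hg]OC(C)=O)C[C@H]3C2)c(Br)c1
F3 | step 8 | 2-[(2R,4aS,7R,8aS)-7-[2-bromo-4-(hydroxymethyl)phenoxy]-4a,7-dimethyldecahydronaphthalen-2-yl]propan-2-ol | OCc1ccc(O[C@]2(C)CC[C@]3(C)CC[C@@H](C(C)(C)O)C[C@H]3C2)c(Br)c1
F4 | step 8 | 2-[(2R,4aS,7R,8aS)-7-[2-bromo-4-(bromomethyl)phenoxy]-4a,7-dimethyldecahydronaphthalen-2-yl]propan-2-ol | BrCc1ccc(O[C@]2(C)CC[C@]3(C)CC[C@@H](C(C)(C)O)C[C@H]3C2)c(Br)c1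
F5 | step 8 | 2-[(2R,4aS,7R,8aS)-7-(4-allyl-2-bromophenoxy)-4a,7-dimethyldecahydronaphthalen-2-yl]propan-2-ol | C=CCc1ccc(O[C@]2(C)CC[C@]3(C)CC[C@@H](C(C)(C)O)C[C@H]3C2)c(Br)c1
F6 | step 8 | 2-allyl-4-(4,4,5,5-tetramethyl-1,3,2-dioxaborolan-2-yl)phenol | C=CCc1cc(B2OC(C)(C)C(C)(C)O2)ccc1O
F7 | step 5 | 4-{[(2R,4aS,7R,8aS)-2,4a-dimethyl-7-(prop-1-en-2-yl)decahydronaphthalen-2-yl]oxy}benzaldehyde | O=Cc1ccc(O[C@]2(C)CC[C@]3(C)CC[C@@H](C(C)=C)C[C@H]3C2)cc1
F8 | step 5 | acetoxy{2-[(2R,4aS,7R,8aS)-7-(4-formylphenoxy)-4a,7-dimethyldecahydronaphthalen-2-yl]-2-hydroxypropyl}mercury | O=Cc1ccc(O[C@]2(C)CC[C@]3(C)CC[C@@H](C(C)(O)C[Hg]OC(C)=O)C[C@H]3C2)cc1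
F9 | step 5 | 2-[(2R,4aS,7R,8aS)-7-[4-(hydroxymethyl)phenoxy]-4a,7-dimethyldecahydronaphthalen-2-yl]propan-2-ol | OCc1ccc(O[C@]2(C)CC[C@]3(C)CC[C@@H](C(C)(C)O)C[C@H]3C2)cc1
F10 | step 5 | 2-[(2R,4aS,7R,8aS)-7-[4-(bromomethyl)phenoxy]-4a,7-dimethyldecahydronaphthalen-2-yl]propan-2-ol | BrCc1ccc(O[C@]2(C)CC[C@]3(C)CC[C@@H](C(C)(C)O)C[C@H]3C2)cc1
F11 | step 4 | (2R,4aS,7R,8aS)-4a-methyl-7-(prop-1-en-2-yl)octahydro-1H-spiro[naphthalene-2,2'-oxirane] (oxirane oxygen axial) | C1O[C@@]12CC[C@]3(C)CC[C@@H](C(C)=C)C[C@H]3C2
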